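**Retrosynthetic overview**
1. The C6 anisate comes from selective acylation of the secondary hydroxyl of the hydroazulene keto diol.
2. The seven-membered ring is formed last, by ring-closing metathesis across C8=C9; C6–C7 comes from chelate-controlled methallylation of a C6 aldehyde.
3. The C4–OH and C6–O bonds come from a photocatalytic O2 insertion into the exocyclic cyclopropane bond (C4–C6) of an allylated thujone silyl enol ether, through a cis-fused dioxolane (retention at C4).
4. The quaternary C1 comes from allylation of the thujone enolate on the face anti to the cyclopropane.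
5. The five-membered ring, the C4 and C5 stereocentres and carbon C6 are bought with (−)-α-thujone; only the seven-membered ring is built.

Assumption: atoms are numbered as in the daucane skeleton of the target (C1 angular methyl carbon, C2 ketone, C3 CH2, C4 carbinol, C5 ring-fusion CH, C6 ester carbon, C7–C10 the other ring carbons). (−)-α-Thujone is taken as enantiopure; the cheaper α/β-thujone mixture from cedar-leaf oil can replace it, because both C-methyl epimers give the same enolate in step 1.

**Step 1**
Reactants: 1 (−)-α-thujone, (1S,4R,5R)-4-methyl-1-(propan-2-yl)bicyclo[3.1.0]hexan-3-one; 2 allyl bromide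
Product: 3 (1S,4R,5S)-4-methyl-1-(propan-2-yl)-4-(prop-2-en-1-yl)bicyclo[3.1.0]hexan-3-one (4-allylthujone; allyl anti to the cyclopropane CH2)
Conditions: KOtBu (1.05 equiv), allyl bromide (1.1 equiv), t-BuOH/THF, 0 °C → rt
Reagents that add atoms: allyl bromide 2, C=CCBr
Why: Enolate C-alkylation under equilibrating conditions goes through the more substituted (tetrasubstituted) potassium enolate, and allyl bromide attacks the face opposite the cyclopropane methylene, so the quaternary C1 is set by the purchased C5 stereocentre.

**Step 2**
Reactants: 3 4-allylthujone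
Product: 4 tert-butyldimethyl{[(1S,4R,5S)-4-methyl-1-(propan-2-yl)-4-(prop-2-en-1-yl)bicyclo[3.1.0]hex-2-en-3-yl]oxy}silane (TBS enol ether, C2=C3 in daucane numbering)
Conditions: TBSOTf, Et3N, CH2Cl2, 0 °C → rt
Reagents that add atoms: tert-butyldimethylsilyl triflate, CC(C)(C)[Si](C)(C)OS(=O)(=O)C(F)(F)F
Why: Soft enolisation/O-silylation can only occur toward C3, the single remaining enolisable position, which places the enol ether π-bond next to the cyclopropane; no stereocentre is touched.

**Step 3**
Reactants: 4 TBS enol ether
Product: 7 keto diol (2R,3S,4R)-4-hydroxy-3-(hydroxymethyl)-2-methyl-4-(propan-2-yl)-2-(prop-2-en-1-yl)cyclopentan-1-one, via dioxolane silyl enol ether 5 (not isolated), via dioxolane ketone 6 (not isolated)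
Conditions: O2 (1 atm), 9-mesityl-3,6-di-tert-butyl-10-phenylacridinium tetrafluoroborate (2 mol%), MeCN/CH2Cl2, 450 nm LEDs, 0 °C; then AcOH/H2O/THF, rt; then Zn dust, rt
Reagents that add atoms: dioxygen, O=O
Why: Proposed new method: a photocatalytic aerobic formal (3+2) insertion of O2 into the exocyclic cyclopropane bond of a β-cyclopropyl silyl enol ether, in which the excited acridinium (about +2.0 V vs SCE) oxidises the enol ether (about +1.3 V) to its radical cation, the spin at C3 sits in a cyclopropylcarbinyl position so the C4–C6 bond that overlaps with the π-SOMO cleaves to a silyloxyallyl cation/primary C6 radical, triplet O2 traps the C6 radical, the acridine radical reduces the peroxyl radical (closing the catalytic cycle), and the peroxide oxygen closes 5-exo onto C4, the electrophilic terminus of the silyloxyallyl cation; since a 1,2-dioxolane can only be cis-fused to the cyclopentane, the key C4–O bond forms on the face that C6 occupied, so the purchased cyclopropane stereocentre becomes the C4 carbinol with retention (4R) and C5 is untouched; the closest known reaction types are the electron-transfer photooxygenation of arylcyclopropanes to 1,2-dioxolanes and the thiyl-radical-mediated oxygenation of vinylcyclopropanes, neither shown on an enol-ether-activated alkylcyclopropane; acid hydrolysis of the enol ether and Zn/AcOH cleavage of the O–O bond then give the diol without base, which would collapse the β-peroxy ketone to an epoxide.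

**Step 4**
Reactants: 7 keto diol
Product: 8 (1R,2R,5R)-2-hydroxy-5-methyl-4-oxo-2-(propan-2-yl)-5-(prop-2-en-1-yl)cyclopentane-1-carbaldehyde (β-hydroxy aldehyde, CHO on C5 cis to the C4 hydroxyl)
Conditions: TEMPO (10 mol%), PhI(OAc)2 (1.1 equiv), CH2Cl2, rt
Reagents that add atoms: none
Why: The oxoammonium (TEMPO/PhI(OAc)2) oxidation takes the primary alcohol to the aldehyde and leaves the tertiary alcohol untouched, under base-free conditions that avoid β-elimination or retro-aldol of the product.

**Step 5**
Reactants: 8 β-hydroxy aldehyde; 9 methallyl bromide (3-bromo-2-methylprop-1-ene)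
Product: 10 (2R,3S,4R)-4-hydroxy-3-[(1S)-1-hydroxy-3-methylbut-3-en-1-yl]-2-methyl-4-(propan-2-yl)-2-(prop-2-en-1-yl)cyclopentan-1-one
Conditions: In powder (1.5 equiv), methallyl bromide (2 equiv), THF/H2O (1:1), rt
Reagents that add atoms: methallyl bromide 9, C=C(C)CBr
Why: The indium-mediated Barbier allylation in water is selective for the aldehyde over the hindered ketone, and the free C4 hydroxyl and the aldehyde oxygen chelate indium so that the allyl group adds from the chelate face carrying H5 rather than the quaternary C1 (Cram-chelate model), which gives the 6S carbinol.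

**Step 6**
Reactants: 10 diene diol
Product: 11 (3R,3aS,4S,8aR)-3,4-dihydroxy-6,8a-dimethyl-3-(propan-2-yl)-2,3,3a,4,5,8-hexahydroazulen-1(8aH)-one (trans-fused hydroazulene keto diol)
Conditions: second-generation Grubbs catalyst RuCl2(=CHPh)(H2IMes)(PCy3) (5 mol%), CH2Cl2 (5 mM), 40 °C
Reagents that add atoms: none
Why: Ring-closing metathesis between the monosubstituted allyl alkene and the 1,1-disubstituted methallyl alkene forms the trisubstituted C8=C9 bond and the seven-membered ring with loss of ethylene; free hydroxyls and the ketone are tolerated and no stereocentre is involved.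

**Step 7**
Reactants: 11 hydroazulene keto diol; 12 4-methoxybenzoyl chloride
Product: 13 (3R,3aS,4S,8aR)-3-hydroxy-6,8a-dimethyl-1-oxo-3-(propan-2-yl)-1,2,3,3a,4,5,8,8a-octahydroazulen-4-yl 4-methoxybenzoate (target)
Conditions: pyridine, DMAP (10 mol%), CH2Cl2, 0 °C → rt
Reagents that add atoms: 4-methoxybenzoyl chloride 12, COc1ccc(C(Cl)=O)cc1
Why: DMAP-catalysed acylation esterifies the secondary C6 hydroxyl with retention, while the tertiary C4 hydroxyl is too hindered to react.

**Compound list**
1 | (−)-α-thujone, (1S,4R,5R)-4-methyl-1-(propan-2-yl)bicyclo[3.1.0]hexan-3-one | C[C@H]1C(=O)C[C@]2(C(C)C)C[C@H]12 | starting material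
2 | allyl bromide | C=CCBr | starting material
3 | (1S,4R,5S)-4-methyl-1-(propan-2-yl)-4-(prop-2-en-1-yl)bicyclo[3.1.0]hexan-3-one | C=CC[C@@]1(C)C(=O)C[C@]2(C(C)C)C[C@H]12 | intermediate
4 | TBS enol ether of 3 (enol ether double bond between C2 and C3, next to the cyclopropane) | C=CC[C@@]1(C)C(O[Si](C)(C)C(C)(C)C)=C[C@]2(C(C)C)C[C@H]12 | intermediate
5 | dioxolane silyl enol ether: 1,2-dioxolane cis-fused across C4–C5 (O–O bridging C4 and the C6 methylene), TBS enol ether retained | C=CC[C@@]1(C)C(O[Si](C)(C)C(C)(C)C)=C[C@]2(C(C)C)OOC[C@H]12 | intermediate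
6 | dioxolane ketone: the same cis-fused 1,2-dioxolane with the C2 ketone free | C=CC[C@@]1(C)C(=O)C[C@]2(C(C)C)OOC[C@H]12 | intermediate
7 | (2R,3S,4R)-4-hydroxy-3-(hydroxymethyl)-2-methyl-4-(propan-2-yl)-2-(prop-2-en-1-yl)cyclopentan-1-one | C=CC[C@@]1(C)C(=O)C[C@@](O)(C(C)C)[C@@H]1CO | intermediate
8 | (1R,2R,5R)-2-hydroxy-5-methyl-4-oxo-2-(propan-2-yl)-5-(prop-2-en-1-yl)cyclopentane-1-carbaldehyde | C=CC[C@@]1(C)C(=O)C[C@@](O)(C(C)C)[C@@H]1C=O | intermediate
9 | methallyl bromide (3-bromo-2-methylprop-1-ene) | C=C(C)CBr | starting material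
10 | (2R,3S,4R)-4-hydroxy-3-[(1S)-1-hydroxy-3-methylbut-3-en-1-yl]-2-methyl-4-(propan-2-yl)-2-(prop-2-en-1-yl)cyclopentan-1-one | C=CC[C@@]1(C)C(=O)C[C@@](O)(C(C)C)[C@@H]1[C@@H](O)CC(C)=C | intermediate
11 | (3R,3aS,4S,8aR)-3,4-dihydroxy-6,8a-dimethyl-3-(propan-2-yl)-2,3,3a,4,5,8-hexahydroazulen-1(8aH)-one | O[C@H]1CC(C)=CC[C@@]2(C)C(=O)C[C@@](O)(C(C)C)[C@H]12 | intermediate
12 | 4-methoxybenzoyl chloride | COc1ccc(C(Cl)=O)cc1 | starting material
13 | (3R,3aS,4S,8aR)-3-hydroxy-6,8a-dimethyl-1-oxo-3-(propan-2-yl)-1,2,3,3a,4,5,8,8a-octahydroazulen-4-yl 4-methoxybenzoate | COc1ccc(C(=O)O[C@H]2CC(C)=CC[C@@]3(C)C(=O)C[C@@](O)(C(C)C)[C@H]23)cc1 | target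

**Totals**
Total step count: 7. Longest linear sequence: 7 steps (1 → 13).

**Steps most likely to fail**

Step 3 (the new photo-oxygenation). The risks are O2 trapping at C3 before the ring opens, over-oxidation of 5, and collapse of the β-peroxy ketone to an epoxide. The fallback uses known reaction types and sets out from 4. N-Iodosuccinimide (THF, −78 °C) gives the α-iodo ketone F1 (iodine on C3, epimer mixture). Catalytic (Bu3Sn)2 under a sunlamp (benzene, rt) runs an iodine-atom-transfer chain: the C3 radical opens the cyclopropane and the primary C6 radical takes iodine from F1, giving the iodomethyl cyclopentenone F2. AgOCOCF3 with anhydrous H2O2 in Et2O replaces iodide by OOH to give the primary hydroperoxide F3. Catalytic Et2NH in CF3CH2OH closes the hydroperoxide onto the enone by 5-exo conjugate addition, which again can only give the cis-fused product. The fallback comes back to the route at 6, which is reduced with Zn/AcOH to 7 as in step 3.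

Step 5 (C6 configuration; fragile β-hydroxy aldehyde). The chelate model may not hold, or the addition may give a mixture. The fallback sets out from 8 and moves the stereo-defining event from the C–C bond to the C–O bond. The C6 epimer of 10, the 6R homoallylic alcohol F4, is cyclised with the same ruthenium catalyst to the 6-epi hydroazulene diol F5. The anisate is then introduced with inversion at C6 by Mitsunobu esterification (4-methoxybenzoic acid, PPh3, DIAD, toluene, 0 °C → rt). The fallback comes back to the route at 13, so either epimer from step 5 can be used.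

Step 1 (regiochemistry of enolate formation, over-alkylation, O-alkylation). The fallback sets out from 1 and replaces the direct SN2 alkylation by a regiospecific palladium-mediated allyl transfer. TMSCl, Et3N, DMF at 130 °C gives the thermodynamic, tetrasubstituted trimethylsilyl enol ether F6. MeLi (THF, 0 °C), then TMEDA and allyl chloroformate at −78 °C, gives the allyl enol carbonate F7. The zerovalent palladium complex Pd(PPh3)4 (5 mol%, THF, rt) effects decarboxylative allylation, delivering the allyl group to the methyl-bearing carbon, again anti to the cyclopropane. The fallback comes back to the route at 3.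

**Further compounds**
F1 | step 3 | α-iodo ketone: 3 bearing iodine on C3 (the CH2 between the ketone and the cyclopropane), C3 epimer mixture | C=CC[C@@]1(C)C(=O)C(I)[C@]2(C(C)C)C[C@H]12
F2 | step 3 | iodomethyl cyclopentenone: 4-(iodomethyl)-5-methyl-3-(propan-2-yl)-5-(prop-2-en-1-yl)cyclopent-2-en-1-one, iodomethyl trans to allyl | C=CC[C@@]1(C)C(=O)C=C(C(C)C)[C@@H]1CI
F3 | step 3 | primary hydroperoxide: 4-(hydroperoxymethyl)-5-methyl-3-(propan-2-yl)-5-(prop-2-en-1-yl)cyclopent-2-en-1-one | C=CC[C@@]1(C)C(=O)C=C(C(C)C)[C@@H]1COO
F4 | step 5 | C6 epimer of 10: (2R,3S,4R)-4-hydroxy-3-[(1R)-1-hydroxy-3-methylbut-3-en-1-yl]-2-methyl-4-(propan-2-yl)-2-(prop-2-en-1-yl)cyclopentan-1-one | C=CC[C@@]1(C)C(=O)C[C@@](O)(C(C)C)[C@@H]1[C@H](O)CC(C)=C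
F5 | step 5 | C6 epimer of 11 (6-epi hydroazulene keto diol) | O[C@@H]1CC(C)=CC[C@@]2(C)C(=O)C[C@@](O)(C(C)C)[C@H]12
F6 | step 1 | thermodynamic trimethylsilyl enol ether of thujone (enol ether double bond to the methyl-bearing carbon) | CC1=C(O[Si](C)(C)C)C[C@]2(C(C)C)C[C@H]12
F7 | step 1 | allyl enol carbonate of thujone (same enol regiochemistry as F6) | CC1=C(OC(=O)OCC=C)C[C@]2(C(C)C)C[C@H]12
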